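Readings and results are calculated with constants of no real substance; the scatter is artificial.

At early times there is nothing to read: the first reading of the earlier runs comes at 1.25 d, far later than 8.0 min.

| flask | Sbt | Tsp | remark | time |
|---|---|---|---|---|
| birch | 0.75 M | 0.30 M | run made earlier |  |
| ash | 3 M | 0.30 M | run made earlier |  |
| alder | 1.5 M | 0.45 M | run made earlier |  |
| flask | 1.5 M | 0.300 M |  | 15 d |

- birch (time / d: Ofp / %, Tgt / %): 1.25: 1.0, 23.6; 2.50: 2.3, 24.2; 4.00: 4.7, 25.3; 6.00: 8.6, 22.2; 10.0: 11.0, 20.7; 20.0: 15.4, 19.7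
- ash (time / d: Ofp / %, Tgt / %): 1.25: 4.2, 41.5; 4.00: 6.7, 37.9; 6.00: 11.5, 32.5; 10.0: 14.5, 32.5; 15.0: 19.7, 29.1; 20.0: 22.6, 28.8
- alder (time / d: Ofp / %, Tgt / %): 1.25: 2.7, 28.6; 2.50: 6.0, 28.4; 5.00: 7.8, 25.9; 10.0: 11.8, 24.6; 20.0: 18.6, 22.3

(readings scatter by 1 percentage point)

1. ratio of Ofp to Tgt at 8.0 min
2. ratio of Ofp to Tgt at 15 d
3. which of Ofp and Tgt there is more of at 15 d

- a reading or a percentage of Tgt counts all its forms, free or not

What do you read from these runs? The ratio [Ofp]/[Tgt], because at 20.0 d birch, ash and alder give 0.782, 0.785 and 0.834 although their charges differ.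

And at 8.0 min, is the ratio near zero? Not if both products come from Sbt side by side, since two products that start together stand at first in the ratio of their formation rates. I call this the starting ratio, the selectivity factor of the pair. Pooling the runs gives 0.0843 at 1.25 d and 0.479 at 10.0 d, and the line through them meets zero time at 0.0279.

Where is that weak? The line crosses a stretch nobody measured, and each reading scatters by 1 percentage point, so this is a rough reading. Its slope adds far less by 8.0 min, so I commit to 0.0279 there. At 15.0 d the ash run reads 0.677, so I expect Tgt ahead in the flask at 15 d.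

The forecast gives 0.001, lower than mine, then 0.67 with Tgt ahead, and it warns: “It could be higher if Tgt is still forming, because its rise was never observed”.

The flask gives 0.0224 and 0.663, with Tgt ahead at 26.5% against 17.6% of Ofp.

    Sbt + Tsp → Sbt.Tsp (k = 5.90 /M/h)
    Sbt ⇌ Ofp (K = 3.00, k = 0.00690 /h)
    Sbt ⇌ Imd (K = 2.80, k = 0.850 /h)
    Tsp2 ⇌ Tgt, rate k4*(cs4 - [Tgt]) while solid is left; crystals form when [Tgt] > cs4 (solubility = 1.00 M, k = 12.0 /h)
    Sbt ⇌ Tgt (K = 2.80, k = 0.310 /h)

In this flask the starting ratio, read as 0.0279 from the runs, stood at 0.0224 at 8.0 min, while the forward half-lives of Sbt at 0.0342 d were 0.093 d toward Tgt and 4.2 d toward Ofp, a quotient of 0.0221. In the flask, binding of Sbt to Tsp reached the midpoint of its turnover at 0.0876 h and Tgt stood at 32.6% at 1.50 d, then the step to Ofp ran on with its midpoint at 5.20 d, and a neighbouring flask charged with 0.18 M of Tsp showed the same ratio at 8.0 min, 0.0224.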